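- At early times the amber run, charged with 0.10 M of solid substrate, told me little about the products: at 6.00 min it read 2.8% isomer of the product and 0% target, with a scatter of 1 percentage point on each reading.

| flask | solid substrate | remark | time |
|---|---|---|---|
| amber | 0.10 M | run made earlier |  |
| flask | 0.050 M |  | 12 h |

- amber (time / min: isomer of the product / %, target / %, solid substrate / %): 6.00: 2.8, 0, 93.5; 12.0: 4.1, 0.2, 89.8; 30.0: 11.8, 4.7, 82.0; 80.0: 28.3, 6.5, 56.6

(scatter of a reading: 1 percentage point)

- as a solid, counted per litre of solution: solid substrate
- at the start none of the solid substrate is in solution

- ratio of isomer of the product to target at 2.5 min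
- ratio of isomer of the product to target at 12 h
- which of isomer of the product and target there is more of at 12 h

- I kept a ledger of the amber run at 80.0 min, in percent of the charge: the solid substrate had lost 43.4%, of which 28.3% stood as isomer of the product and 6.5% as target, leaving a gap of 8.60%, which I booked as dissolved material that the readings do not show.
- Dividing one product by the other within a reading sets the two side by side at one moment, though the result can still change from reading to reading, and this gave 4.35 at 80.0 min; I call that value S, the latest split (a selectivity), isomer of the product per target in one reading.
- At 30.0 min the same division gave 2.51, so I reckoned that the split rises with time: near that value at 2.5 min, near S at 12 h, with isomer of the product ahead.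
- The amber solid fell by 0.499 mM min⁻¹; at that pace the 0.050 M in the new flask would last about 100 min, shorter than 12 h.
- The forecast gave 4 (3.2 to 6) at 2.5 min, 4 (2 to 5) at 12 h, and isomer of the product ahead, on this ground: “So I read these as parallel products with isomer:target about 4.” My rising split differs from that.
- The flask gave 2.04 at 2.5 min and 4.97 at 12 h, with isomer of the product ahead, 63.4% against 12.8%; its ledger closed with 23.8% starting material in the gap.

    starting material ⇌ isomer of the product (K = 2.66, k = 0.0148 s⁻¹)
    solid substrate ⇌ starting material, rate k2*(cs2 - [starting material]) while solid is left; crystals form when [starting material] > cs2 (solubility = 20.0 mM, k = 6.32 × 10⁻⁴ s⁻¹)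
    starting material ⇌ target (K = 0.535, k = 0.0264 s⁻¹)

In the flask the relaxation half-life of starting material and isomer of the product by their step alone, 0.567 min, is shorter than the run of 12 h, and the ratio stood at 4.97, beside 4.97 from the two equilibrium constants, in which time has dropped out; a run ten times as long leaves that ratio unchanged. I carried S to the neighbour flask with 0.20 M of solid substrate, which still held 58.1% solid at 12 h: its 26.6% isomer of the product divided by 4.35 gives 6.11% target, and that flask stood at 5.34%.

The earlier runs and the new flask are simulated with made-up constants, noise included.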